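**Retrosynthetic overview**

1. Ring A is a hexasubstituted benzene in which carbon-bearing atoms (C1 CH2 arm, C3 aroyl, C5 alkenyl) alternate with oxygen-bearing atoms (C2 OH, C4 OH, C6 OMe). It is therefore cut into one ketene unit (C6 + C1) and two ynol ether units (C2 + C3 and C4 + C5).
2. Ring A, the only ring to be built, is closed in one operation from a 3-siloxycyclobutenone (C6, C1, C2, C3) and an enynyl silyl ether (C4, C5). C5–C6 and C3–C4 form by [2+2] cycloaddition, C1–C6 by 6π electrocyclisation, and the only phenol set free is the C6 oxygen that must be methylated.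
3. The cyclobutenone comes from [2+2] cycloaddition of a Wolff ketene (acid cut from (R)-limonene, which supplies the only stereocenter) with a siloxyalkyne built from 3-hydroxybenzaldehyde and ethynylmagnesium bromide. The enynyl ether comes from Kowalski homologation of ethyl (E)-4-methylpent-2-enoate.
4. C3 travels as a silylated diaryl carbinol, because an acyl group would make the ynol ether electron-poor and the vinylketene an acylketene. End game: O-methylation, triethylsilyl removal, oxidation, desilylation.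

Key step: step 11

Remark: the carbinol carbon and ring carbon C4 of the cyclobutenone are carried as stereoisomer mixtures because both become sp2 later. The single (R) stereocenter of the target is C4 of (R)-limonene and is never touched (the limonene ring CH2 next to the alkene CH becomes the ArCH2 carbon).

**Route**

Step 1
Reactants: 1 (R)-(+)-limonene
Product: 3 (3R)-6-oxo-3-(prop-1-en-2-yl)heptanal, via secondary ozonide 2 (not isolated)
Conditions: O3 (1 equiv, Sudan Red 7B end point), CH2Cl2, −78 °C; PPh3, −78 °C → rt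
Reagents that add atoms: ozone, [O-][O+]=O
Why: Ozonolysis with reductive work-up cleaves the more electron-rich trisubstituted ring alkene faster than the 1,1-disubstituted isopropenyl group, and the stereocenter is not involved.

Step 2
Reactants: 3 (3R)-6-oxo-3-(prop-1-en-2-yl)heptanal
Product: 4 (3R)-6-oxo-3-(prop-1-en-2-yl)heptanoic acid
Conditions: NaClO2, NaH2PO4, 2-methylbut-2-ene, t-BuOH/H2O, 0 °C → rt
Reagents that add atoms: sodium chlorite, [Na+].[O-]Cl=O
Why: Pinnick oxidation converts the aldehyde into the acid under buffered conditions, with 2-methylbut-2-ene trapping HOCl so that the isopropenyl group survives.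

Step 3
Reactants: 4 (3R)-6-oxo-3-(prop-1-en-2-yl)heptanoic acid
Product: 5 (3R)-6-methyl-3-(prop-1-en-2-yl)hept-6-enoic acid
Conditions: Ph3PCH3Br, KOt-Bu (excess), THF, 0 °C → rt; aq. citric acid work-up
Reagents that add atoms: methyltriphenylphosphonium bromide, C[P+](c1ccccc1)(c1ccccc1)c1ccccc1.[Br-]
Why: Wittig methylenation of the methyl ketone proceeds in the presence of the inert carboxylate, and the stereocenter is not alpha to a carbonyl group, so it cannot epimerise.

Step 4
Reactants: 5 (3R)-6-methyl-3-(prop-1-en-2-yl)hept-6-enoic acid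
Product: 7 (4R)-1-diazo-7-methyl-4-(prop-1-en-2-yl)oct-7-en-2-one, via mixed anhydride 6 (not isolated)
Conditions: i-BuOCOCl, N-methylmorpholine, THF, −15 °C; CH2N2, Et2O, 0 °C → rt
Reagents that add atoms: diazomethane, C=[N+]=[N-]
Why: Acylation of diazomethane by a mixed carbonic anhydride (first stage of the Arndt–Eistert sequence) gives the diazoketone without free HCl, which would add to the 1,1-disubstituted alkenes.

Step 5
Reactants: 8 3-hydroxybenzaldehyde
Product: 9 3-(triisopropylsilyloxy)benzaldehyde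
Conditions: TIPSCl, imidazole, DMF, rt
Reagents that add atoms: chlorotriisopropylsilane, CC(C)[Si](Cl)(C(C)C)C(C)C
Why: Imidazole-mediated silylation protects the phenol as an aryl triisopropylsilyl ether that withstands the Grignard, amide-base and peroxide steps that follow.

Step 6
Reactants: 9 3-(triisopropylsilyloxy)benzaldehyde; 10 ethynylmagnesium bromide
Product: 11 rac-1-[3-(triisopropylsilyloxy)phenyl]prop-2-yn-1-ol
Conditions: THF, 0 °C; aq. NH4Cl
Reagents that add atoms: none
Why: 1,2-Addition of the alkynyl Grignard reagent to the aldehyde gives the propargylic alcohol; the carbinol centre forms racemic, which is accepted because it becomes the ketone carbon in step 14.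

Step 7
Reactants: 11 rac-1-[3-(triisopropylsilyloxy)phenyl]prop-2-yn-1-ol
Product: 12 rac-triethyl({1-[3-(triisopropylsilyloxy)phenyl]prop-2-yn-1-yl}oxy)silane
Conditions: TESCl, imidazole, CH2Cl2, 0 °C → rt
Reagents that add atoms: chlorotriethylsilane, CC[Si](Cl)(CC)CC
Why: Silylation of the secondary alcohol gives an alkyl triethylsilyl ether, chosen because it can later be cleaved by buffered HF in the presence of aryl triisopropylsilyl ethers.

Step 8
Reactants: 12 rac-triethyl({1-[3-(triisopropylsilyloxy)phenyl]prop-2-yn-1-yl}oxy)silane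
Product: 15 rac-triethyl({1-[3-(triisopropylsilyloxy)phenyl]-3-(triisopropylsilyloxy)prop-2-yn-1-yl}oxy)silane, via lithium acetylide 13 (not isolated), via lithium ynolate 14 (not isolated)
Conditions: LiN(SiMe3)2, t-BuOOH, THF, −78 → 0 °C; TIPSOTf, −78 °C; chromatography on Et3N-deactivated silica
Reagents that add atoms: tert-butyl hydroperoxide, CC(C)(C)OO; triisopropylsilyl trifluoromethanesulfonate, CC(C)[Si](OS(=O)(=O)C(F)(F)F)(C(C)C)C(C)C
Why: Oxidation of the lithium acetylide by lithium tert-butyl peroxide gives the lithium ynolate (Julia ynolate synthesis), which the bulky silyl triflate silylates on oxygen, the standard route from terminal alkynes to triisopropylsiloxyalkynes.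

Step 9
Reactants: 7 (4R)-1-diazo-7-methyl-4-(prop-1-en-2-yl)oct-7-en-2-one; 15 rac-triethyl({1-[3-(triisopropylsilyloxy)phenyl]-3-(triisopropylsilyloxy)prop-2-yn-1-yl}oxy)silane
Product: 17 4-[(2R)-5-methyl-2-(prop-1-en-2-yl)hex-5-en-1-yl]-2-{(triethylsilyloxy)[3-(triisopropylsilyloxy)phenyl]methyl}-3-(triisopropylsilyloxy)cyclobut-2-en-1-one (diastereomer mixture at ring C4 and the carbinol carbon), via ketene 16 (not isolated)
Conditions: hν (365 nm), CH2Cl2, rt, 15 in slight excess
Reagents that add atoms: none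
Why: Photochemical Wolff rearrangement of the diazoketone releases the monoalkylketene at low stationary concentration, and this adds [2+2] to the siloxyalkyne with the known regiochemistry (ketene carbonyl carbon to the alkyne carbon remote from oxygen); light of 365 nm is not absorbed by the product, and the unselectively formed ring stereocenter C4 is lost on aromatisation.

Step 10
Reactants: 18 ethyl (E)-4-methylpent-2-enoate
Product: 21 (E)-triisopropyl[(5-methylhex-3-en-1-yn-1-yl)oxy]silane, via dibromo enolate 19 (not isolated), via lithium enynolate 20 (not isolated)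
Conditions: CH2Br2, lithium 2,2,6,6-tetramethylpiperidide, THF, −78 °C; 18; LiN(SiMe3)2; n-BuLi, −78 °C → rt; TIPSCl, −78 °C → rt
Reagents that add atoms: dibromomethane, BrCBr; chlorotriisopropylsilane, CC(C)[Si](Cl)(C(C)C)C(C)C
Why: Kowalski ester homologation: LiCHBr2 adds 1,2 to the ester, the derived dibromo enolate undergoes Br/Li exchange and 1,2-shift of the alkenyl group with retention of the (E) geometry to the ynolate, and the bulky chlorosilane silylates it on oxygen.

Step 11
Reactants: 17 4-[(2R)-5-methyl-2-(prop-1-en-2-yl)hex-5-en-1-yl]-2-{(triethylsilyloxy)[3-(triisopropylsilyloxy)phenyl]methyl}-3-(triisopropylsilyloxy)cyclobut-2-en-1-one; 21 (E)-triisopropyl[(5-methylhex-3-en-1-yn-1-yl)oxy]silane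
Product: 26 2-[(E)-3-methylbut-1-en-1-yl]-6-[(2R)-5-methyl-2-(prop-1-en-2-yl)hex-5-en-1-yl]-4-{(triethylsilyloxy)[3-(triisopropylsilyloxy)phenyl]methyl}-3,5-bis(triisopropylsilyloxy)phenol, via vinylketene 22 (not isolated), via 4-vinylcyclobutenone 23 (not isolated), via dienylketene 24 (not isolated), via cyclohexadienone 25 (not isolated)
Conditions: 21 (1.5 equiv), toluene, 80 → 110 °C, sealed tube, Ar
Reagents that add atoms: none
Why: Heating opens cyclobutenone 17 by 4π electrocyclic cleavage of its C1–C4 bond to vinylketene 22, whose ketene carbon (future C6 of ring A) is attacked by the alkyne carbon of 21 remote from oxygen (future C5), and the [2+2] cycloaddition also joins future C3 to C4 to give 4-vinylcyclobutenone 23. A second 4π opening gives dienylketene 24, whose 6π electrocyclisation forms C1–C6 to give cyclohexadienone 25, which tautomerises to phenol 26. The closest known reaction is the cyclobutenone–siloxyalkyne benzannulation (Danheiser benzannulation), which has been used with 3-siloxycyclobutenones to make resorcinols. Ring A is closed by thermal disrotatory 6π electrocyclisation of a ketene-terminated triene, all six ring atoms coming from the three two-carbon units. No stereocenter is created: ring C4 of 17 becomes aromatic C1 and the carbinol centre is later oxidised, so all diastereomers of 17 converge, while the neutral thermal conditions leave the remote (R) centre and the acid-sensitive isopropenyl groups alone. The step needs regioselectivity only, which is secured by the polarisation of the ynol ether (nucleophilic carbon beta to oxygen, electrophilic ketene carbon) and by the single vinyl group on the quaternary carbon of 23, which allows one 6π closure and leaves the C6 oxygen as the only free phenol.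

Step 12
Reactants: 26 2-[(E)-3-methylbut-1-en-1-yl]-6-[(2R)-5-methyl-2-(prop-1-en-2-yl)hex-5-en-1-yl]-4-{(triethylsilyloxy)[3-(triisopropylsilyloxy)phenyl]methyl}-3,5-bis(triisopropylsilyloxy)phenol
Product: 27 methyl ether of 26 (ring A: C1 (R)-arm, C2 OTIPS, C3 CH(OSiEt3)[3-(triisopropylsilyloxy)phenyl], C4 OTIPS, C5 (E)-3-methylbut-1-enyl, C6 OMe)
Conditions: MeI, K2CO3, acetone, 50 °C
Reagents that add atoms: iodomethane, CI
Why: Williamson methylation of the only free phenol; the silyl ethers sit meta to the phenoxide, so no silyl migration is possible, and carbonate in acetone does not cleave aryl triisopropylsilyl ethers.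

Step 13
Reactants: 27 methyl ether of 26
Product: 28 {4-methoxy-3-[(E)-3-methylbut-1-en-1-yl]-5-[(2R)-5-methyl-2-(prop-1-en-2-yl)hex-5-en-1-yl]-2,6-bis(triisopropylsilyloxy)phenyl}[3-(triisopropylsilyloxy)phenyl]methanol (both carbinol epimers)
Conditions: HF·pyridine, pyridine, THF, 0 °C
Reagents that add atoms: none
Why: Under pyridine-buffered, weakly acidic fluoride conditions an alkyl triethylsilyl ether is cleaved at silicon much faster than aryl triisopropylsilyl ethers, and the buffer protects the isopropenyl groups and the ionisable diaryl carbinol.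

Step 14
Reactants: 28 {4-methoxy-3-[(E)-3-methylbut-1-en-1-yl]-5-[(2R)-5-methyl-2-(prop-1-en-2-yl)hex-5-en-1-yl]-2,6-bis(triisopropylsilyloxy)phenyl}[3-(triisopropylsilyloxy)phenyl]methanol
Product: 29 {4-methoxy-3-[(E)-3-methylbut-1-en-1-yl]-5-[(2R)-5-methyl-2-(prop-1-en-2-yl)hex-5-en-1-yl]-2,6-bis(triisopropylsilyloxy)phenyl}[3-(triisopropylsilyloxy)phenyl]methanone
Conditions: Dess–Martin periodinane, pyridine, CH2Cl2, 0 °C → rt
Reagents that add atoms: none
Why: Dess–Martin oxidation of the activated diaryl carbinol under buffered, non-acidic conditions removes the mixed carbinol stereocenter and leaves the alkenes and silyl ethers untouched.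

Step 15
Reactants: 29 {4-methoxy-3-[(E)-3-methylbut-1-en-1-yl]-5-[(2R)-5-methyl-2-(prop-1-en-2-yl)hex-5-en-1-yl]-2,6-bis(triisopropylsilyloxy)phenyl}[3-(triisopropylsilyloxy)phenyl]methanone
Product: 30 {2,6-dihydroxy-4-methoxy-3-[(E)-3-methylbut-1-en-1-yl]-5-[(2R)-5-methyl-2-(prop-1-en-2-yl)hex-5-en-1-yl]phenyl}(3-hydroxyphenyl)methanone (CNP0208548.1)
Conditions: Bu4NF, AcOH, THF, 0 °C → rt
Reagents that add atoms: none
Why: Fluoride cleaves the three aryl silyl ethers readily, and acetic acid buffering keeps the resulting phenols protonated so that the (E)-alkenyl and isopropenyl groups are not affected.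

**Compound list**

1 | (R)-(+)-limonene | CC1=CC[C@@H](CC1)C(C)=C | starting material
2 | (4R)-1-methyl-4-(prop-1-en-2-yl)-7,8,9-trioxabicyclo[4.2.1]nonane (secondary ozonide, mixture at the acetal carbons) | CC12OOC(O1)C[C@@H](CC2)C(C)=C | intermediate (not isolated)
3 | (3R)-6-oxo-3-(prop-1-en-2-yl)heptanal | O=CC[C@@H](CCC(C)=O)C(C)=C | intermediate
4 | (3R)-6-oxo-3-(prop-1-en-2-yl)heptanoic acid | OC(=O)C[C@@H](CCC(C)=O)C(C)=C | intermediate
5 | (3R)-6-methyl-3-(prop-1-en-2-yl)hept-6-enoic acid | OC(=O)C[C@@H](CCC(C)=C)C(C)=C | intermediate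
6 | isobutyl carbonic (3R)-6-methyl-3-(prop-1-en-2-yl)hept-6-enoic anhydride | CC(C)COC(=O)OC(=O)C[C@@H](CCC(C)=C)C(C)=C | intermediate (not isolated)
7 | (4R)-1-diazo-7-methyl-4-(prop-1-en-2-yl)oct-7-en-2-one | [N-]=[N+]=CC(=O)C[C@@H](CCC(C)=C)C(C)=C | intermediate
8 | 3-hydroxybenzaldehyde | O=Cc1cccc(O)c1 | starting material
9 | 3-(triisopropylsilyloxy)benzaldehyde | O=Cc1cccc(O[Si](C(C)C)(C(C)C)C(C)C)c1 | intermediate
10 | ethynylmagnesium bromide | C#C[Mg]Br | starting material
11 | rac-1-[3-(triisopropylsilyloxy)phenyl]prop-2-yn-1-ol | C#CC(O)c1cccc(O[Si](C(C)C)(C(C)C)C(C)C)c1 | intermediate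
12 | rac-triethyl({1-[3-(triisopropylsilyloxy)phenyl]prop-2-yn-1-yl}oxy)silane | C#CC(O[Si](CC)(CC)CC)c1cccc(O[Si](C(C)C)(C(C)C)C(C)C)c1 | intermediate
13 | lithium acetylide of 12 | [Li]C#CC(O[Si](CC)(CC)CC)c1cccc(O[Si](C(C)C)(C(C)C)C(C)C)c1 | intermediate (not isolated)
14 | lithium 3-(triethylsilyloxy)-3-[3-(triisopropylsilyloxy)phenyl]prop-1-yn-1-olate | [Li+].[O-]C#CC(O[Si](CC)(CC)CC)c1cccc(O[Si](C(C)C)(C(C)C)C(C)C)c1 | intermediate (not isolated)
15 | rac-triethyl({1-[3-(triisopropylsilyloxy)phenyl]-3-(triisopropylsilyloxy)prop-2-yn-1-yl}oxy)silane | CC(C)[Si](C(C)C)(C(C)C)OC#CC(O[Si](CC)(CC)CC)c1cccc(O[Si](C(C)C)(C(C)C)C(C)C)c1 | intermediate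
16 | (4R)-7-methyl-4-(prop-1-en-2-yl)octa-1,7-dien-1-one (ketene) | O=C=CC[C@@H](CCC(C)=C)C(C)=C | intermediate (not isolated)
17 | 4-[(2R)-5-methyl-2-(prop-1-en-2-yl)hex-5-en-1-yl]-2-{(triethylsilyloxy)[3-(triisopropylsilyloxy)phenyl]methyl}-3-(triisopropylsilyloxy)cyclobut-2-en-1-one (diastereomer mixture) | O=C1C(C(O[Si](CC)(CC)CC)c2cccc(O[Si](C(C)C)(C(C)C)C(C)C)c2)=C(O[Si](C(C)C)(C(C)C)C(C)C)C1C[C@@H](CCC(C)=C)C(C)=C | intermediate (key-step precursor)
18 | ethyl (E)-4-methylpent-2-enoate | CCOC(=O)/C=C/C(C)C | starting material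
19 | lithium (E)-1,1-dibromo-5-methylhexa-1,3-dien-2-olate | [Li+].[O-]C(/C=C/C(C)C)=C(Br)Br | intermediate (not isolated)
20 | lithium (E)-5-methylhex-3-en-1-yn-1-olate | [Li+].[O-]C#C/C=C/C(C)C | intermediate (not isolated)
21 | (E)-triisopropyl[(5-methylhex-3-en-1-yn-1-yl)oxy]silane | CC(C)/C=C/C#CO[Si](C(C)C)(C(C)C)C(C)C | intermediate (key-step precursor)
22 | (6R)-9-methyl-6-(prop-1-en-2-yl)-2-{(triethylsilyloxy)[3-(triisopropylsilyloxy)phenyl]methyl}-3-(triisopropylsilyloxy)deca-1,3,9-trien-1-one (vinylketene, alkene geometry not fixed) | O=C=C(C(O[Si](CC)(CC)CC)c1cccc(O[Si](C(C)C)(C(C)C)C(C)C)c1)C(O[Si](C(C)C)(C(C)C)C(C)C)=CC[C@@H](CCC(C)=C)C(C)=C | intermediate (not isolated)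
23 | cyclobut-2-en-1-one with C2 (E)-3-methylbut-1-enyl, C3 OTIPS and quaternary C4 bearing CH(OSiEt3)[3-(triisopropylsilyloxy)phenyl] and the 1-(triisopropylsilyloxy)alk-1-enyl chain of the (R)-arm | O=C1C(/C=C/C(C)C)=C(O[Si](C(C)C)(C(C)C)C(C)C)C1(C(O[Si](CC)(CC)CC)c2cccc(O[Si](C(C)C)(C(C)C)C(C)C)c2)C(O[Si](C(C)C)(C(C)C)C(C)C)=CC[C@@H](CCC(C)=C)C(C)=C | intermediate (not isolated)
24 | dienylketene: 2-[(E)-3-methylbut-1-enyl]-3,5-bis(triisopropylsilyloxy)-4-{(triethylsilyloxy)[3-(triisopropylsilyloxy)phenyl]methyl}-substituted (8R)-11-methyl-8-(prop-1-en-2-yl)dodeca-1,3,5,11-tetraen-1-one | O=C=C(/C=C/C(C)C)C(O[Si](C(C)C)(C(C)C)C(C)C)=C(C(O[Si](CC)(CC)CC)c1cccc(O[Si](C(C)C)(C(C)C)C(C)C)c1)C(O[Si](C(C)C)(C(C)C)C(C)C)=CC[C@@H](CCC(C)=C)C(C)=C | intermediate (not isolated)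
25 | cyclohexa-2,4-dien-1-one keto tautomer of 26 (C6 sp3, bearing H and the (R)-arm) | O=C1C(/C=C/C(C)C)=C(O[Si](C(C)C)(C(C)C)C(C)C)C(C(O[Si](CC)(CC)CC)c2cccc(O[Si](C(C)C)(C(C)C)C(C)C)c2)=C(O[Si](C(C)C)(C(C)C)C(C)C)C1C[C@@H](CCC(C)=C)C(C)=C | intermediate (not isolated)
26 | 2-[(E)-3-methylbut-1-en-1-yl]-6-[(2R)-5-methyl-2-(prop-1-en-2-yl)hex-5-en-1-yl]-4-{(triethylsilyloxy)[3-(triisopropylsilyloxy)phenyl]methyl}-3,5-bis(triisopropylsilyloxy)phenol | C=C(C)CC[C@H](Cc1c(O[Si](C(C)C)(C(C)C)C(C)C)c(C(O[Si](CC)(CC)CC)c2cccc(O[Si](C(C)C)(C(C)C)C(C)C)c2)c(O[Si](C(C)C)(C(C)C)C(C)C)c(/C=C/C(C)C)c1O)C(=C)C | intermediate (key-step product)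
27 | methyl ether of 26 (C6 OMe) | C=C(C)CC[C@H](Cc1c(O[Si](C(C)C)(C(C)C)C(C)C)c(C(O[Si](CC)(CC)CC)c2cccc(O[Si](C(C)C)(C(C)C)C(C)C)c2)c(O[Si](C(C)C)(C(C)C)C(C)C)c(/C=C/C(C)C)c1OC)C(=C)C | intermediate
28 | {4-methoxy-3-[(E)-3-methylbut-1-en-1-yl]-5-[(2R)-5-methyl-2-(prop-1-en-2-yl)hex-5-en-1-yl]-2,6-bis(triisopropylsilyloxy)phenyl}[3-(triisopropylsilyloxy)phenyl]methanol | C=C(C)CC[C@H](Cc1c(O[Si](C(C)C)(C(C)C)C(C)C)c(C(O)c2cccc(O[Si](C(C)C)(C(C)C)C(C)C)c2)c(O[Si](C(C)C)(C(C)C)C(C)C)c(/C=C/C(C)C)c1OC)C(=C)C | intermediate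
29 | {4-methoxy-3-[(E)-3-methylbut-1-en-1-yl]-5-[(2R)-5-methyl-2-(prop-1-en-2-yl)hex-5-en-1-yl]-2,6-bis(triisopropylsilyloxy)phenyl}[3-(triisopropylsilyloxy)phenyl]methanone | C=C(C)CC[C@H](Cc1c(O[Si](C(C)C)(C(C)C)C(C)C)c(C(=O)c2cccc(O[Si](C(C)C)(C(C)C)C(C)C)c2)c(O[Si](C(C)C)(C(C)C)C(C)C)c(/C=C/C(C)C)c1OC)C(=C)C | intermediate
30 | {2,6-dihydroxy-4-methoxy-3-[(E)-3-methylbut-1-en-1-yl]-5-[(2R)-5-methyl-2-(prop-1-en-2-yl)hex-5-en-1-yl]phenyl}(3-hydroxyphenyl)methanone (CNP0208548.1) | C=C(C)CC[C@H](Cc1c(O)c(C(=O)c2cccc(O)c2)c(O)c(/C=C/C(C)C)c1OC)C(=C)C | target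

**Totals**

Total step count: 15. Longest linear sequence: 10 steps (steps 1–4, 9, 11–15 from (R)-limonene; the sequence from 3-hydroxybenzaldehyde, steps 5–9 and 11–15, is equally long).

**Steps most likely to fail**

Step 11. The branched CH(OSiEt3)Ar group on the ketene carbon of 22 may slow the [2+2] cycloaddition so much that reversible reclosure to 17 and thermal decay of 21 (1,3-silyl shift, oligomerisation) take over. The fallback sets out from 7 and 21 and comes back at 28: C3 is carried as an unbranched CH2OSi group and the aryl ring is added after ring A exists. Commercial tert-butyldimethyl(prop-2-yn-1-yloxy)silane (C#CCO[Si](C)(C)C(C)(C)C) is converted as in step 8 (LiN(SiMe3)2, t-BuOOH; TIPSOTf) into tert-butyldimethyl{[3-(triisopropylsilyloxy)prop-2-yn-1-yl]oxy}silane F1. Photolysis of 7 with F1 as in step 9 should give 2-[(tert-butyldimethylsilyloxy)methyl]-4-[(2R)-5-methyl-2-(prop-1-en-2-yl)hex-5-en-1-yl]-3-(triisopropylsilyloxy)cyclobut-2-en-1-one F2. Heating F2 with 21 in toluene should give the ring A phenol with CH2OTBS at C3 F3, and MeI/K2CO3 its methyl ether F4. HF·pyridine/pyridine cleaves the primary silyl ether to the benzylic alcohol F5, and Dess–Martin periodinane gives the hindered benzaldehyde F6. Separately, 3-bromophenol (TIPSCl, imidazole) gives (3-bromophenoxy)triisopropylsilane F7, which with Mg in THF gives [3-(triisopropylsilyloxy)phenyl]magnesium bromide F8. Addition of F8 to F6 gives carbinol 28, and steps 14 and 15 follow unchanged.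

Step 9. The monoalkylketene may dimerise, or carbene-type side reactions and photodegradation of 15 may outrun the cycloaddition during irradiation. The fallback sets out from 7 and comes back at 17: the ketene is made without light by dehydrochlorination. Wolff rearrangement of 7 in aqueous THF (PhCO2Ag cat., Et3N; Arndt–Eistert homologation) gives (4R)-7-methyl-4-(prop-1-en-2-yl)oct-7-enoic acid F9. 1-Chloro-N,N,2-trimethylprop-1-en-1-amine in CH2Cl2 converts it under neutral conditions into (4R)-7-methyl-4-(prop-1-en-2-yl)oct-7-enoyl chloride F10. Slow addition of F10 to 15 and Et3N in CH2Cl2 generates ketene 16 at low concentration, and 15 traps it to give 17.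

Step 13. Instead of clean Si–O cleavage, the doubly benzylic carbon (stabilised by three oxygen substituents on ring A) may ionise under the weakly acidic fluoride, or aryl silyl groups may be lost early. The fallback sets out from 27 and comes back at 30: oxidation and deprotection are taken in the reverse order. Bu4NF/AcOH in THF removes all four silyl groups to give {2,6-dihydroxy-4-methoxy-3-[(E)-3-methylbut-1-en-1-yl]-5-[(2R)-5-methyl-2-(prop-1-en-2-yl)hex-5-en-1-yl]phenyl}(3-hydroxyphenyl)methanol F11, which is kept cold and neutral. Activated MnO2 in EtOAc then oxidises the diaryl carbinol selectively to target 30.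

**Further compounds**

F1 | step 11 | tert-butyldimethyl{[3-(triisopropylsilyloxy)prop-2-yn-1-yl]oxy}silane | CC(C)[Si](C(C)C)(C(C)C)OC#CCO[Si](C)(C)C(C)(C)C
F2 | step 11 | 2-[(tert-butyldimethylsilyloxy)methyl]-4-[(2R)-5-methyl-2-(prop-1-en-2-yl)hex-5-en-1-yl]-3-(triisopropylsilyloxy)cyclobut-2-en-1-one | O=C1C(CO[Si](C)(C)C(C)(C)C)=C(O[Si](C(C)C)(C(C)C)C(C)C)C1C[C@@H](CCC(C)=C)C(C)=C
F3 | step 11 | 4-[(tert-butyldimethylsilyloxy)methyl]-2-[(E)-3-methylbut-1-en-1-yl]-6-[(2R)-5-methyl-2-(prop-1-en-2-yl)hex-5-en-1-yl]-3,5-bis(triisopropylsilyloxy)phenol | C=C(C)CC[C@H](Cc1c(O[Si](C(C)C)(C(C)C)C(C)C)c(CO[Si](C)(C)C(C)(C)C)c(O[Si](C(C)C)(C(C)C)C(C)C)c(/C=C/C(C)C)c1O)C(=C)C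
F4 | step 11 | methyl ether of F3 | C=C(C)CC[C@H](Cc1c(O[Si](C(C)C)(C(C)C)C(C)C)c(CO[Si](C)(C)C(C)(C)C)c(O[Si](C(C)C)(C(C)C)C(C)C)c(/C=C/C(C)C)c1OC)C(=C)C
F5 | step 11 | {4-methoxy-3-[(E)-3-methylbut-1-en-1-yl]-5-[(2R)-5-methyl-2-(prop-1-en-2-yl)hex-5-en-1-yl]-2,6-bis(triisopropylsilyloxy)phenyl}methanol | C=C(C)CC[C@H](Cc1c(O[Si](C(C)C)(C(C)C)C(C)C)c(CO)c(O[Si](C(C)C)(C(C)C)C(C)C)c(/C=C/C(C)C)c1OC)C(=C)C
F6 | step 11 | 4-methoxy-3-[(E)-3-methylbut-1-en-1-yl]-5-[(2R)-5-methyl-2-(prop-1-en-2-yl)hex-5-en-1-yl]-2,6-bis(triisopropylsilyloxy)benzaldehyde | C=C(C)CC[C@H](Cc1c(O[Si](C(C)C)(C(C)C)C(C)C)c(C=O)c(O[Si](C(C)C)(C(C)C)C(C)C)c(/C=C/C(C)C)c1OC)C(=C)C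
F7 | step 11 | (3-bromophenoxy)triisopropylsilane | Brc1cccc(O[Si](C(C)C)(C(C)C)C(C)C)c1
F8 | step 11 | [3-(triisopropylsilyloxy)phenyl]magnesium bromide | Br[Mg]c1cccc(O[Si](C(C)C)(C(C)C)C(C)C)c1
F9 | step 9 | (4R)-7-methyl-4-(prop-1-en-2-yl)oct-7-enoic acid | OC(=O)CC[C@@H](CCC(C)=C)C(C)=C
F10 | step 9 | (4R)-7-methyl-4-(prop-1-en-2-yl)oct-7-enoyl chloride | ClC(=O)CC[C@@H](CCC(C)=C)C(C)=C
F11 | step 13 | {2,6-dihydroxy-4-methoxy-3-[(E)-3-methylbut-1-en-1-yl]-5-[(2R)-5-methyl-2-(prop-1-en-2-yl)hex-5-en-1-yl]phenyl}(3-hydroxyphenyl)methanol | C=C(C)CC[C@H](Cc1c(O)c(C(O)c2cccc(O)c2)c(O)c(/C=C/C(C)C)c1OC)C(=C)C
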